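The synthesis rests on disconnecting the aryl ether bond O1–C8a of pyran ring C of the upper flavan unit, which sits meta to the 7-oxygen of ring A. A palladium-catalysed intramolecular etherification of the C2 carbinol onto a C8a chloride closes ring C last, with retention at C2 and C3, which are set beforehand in the open chain. Because ring A stays a non-nucleophilic chloroarene until then, catechol ring B (C6') rather than ring A can be joined to C4 of a fustin-derived lower unit. The precursor is an erythro 1,3-diarylpropane-1,2-diol 2-benzyl ether whose 3-aryl group bears the chlorine and whose 1-aryl group carries the perbenzylated 4-flavanyl substituent.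

Key step: step 11

Assumption: (2R,3R)-fustin (the natural trans-dihydroflavonol), 1,2-bis(benzyloxy)benzene, 4-bromo-3-chlorophenol and methyl (2S)-glycidate are taken as purchasable; "upper unit" means rings A, C, B (the chroman closed in step 11) and "lower unit" means rings D, F, E (the 4-aryl chroman from fustin).

Step 1
Reactants: 1 (2R,3R)-fustin
Product: 3 (2R,3R,4R)-2-(3,4-diacetoxyphenyl)chromane-3,4,7-triyl triacetate (2,3-trans-3,4-trans pentaacetate), via (+)-mollisacacidin 2 (not isolated)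
Conditions: NaBH4, EtOH, 0 °C to rt; AcOH, evaporate; then Ac2O, pyridine, DMAP (cat.), rt
Reagents that add atoms: acetic anhydride, CC(=O)OC(C)=O
Why: Borohydride reduction of the C4 ketone of a trans-dihydroflavonol should give the 2,3-trans-3,4-trans diol (C4 is erased in step 2 anyway), and peracetylation of the crude acid-labile diol protects it and makes rings D and E poor nucleophiles for the next step.

Step 2
Reactants: 3 pentaacetate; 4 1,2-bis(benzyloxy)benzene
Product: 5 (2R,3S,4R)-4-[3,4-bis(benzyloxy)phenyl]-2-(3,4-diacetoxyphenyl)chromane-3,7-diyl diacetate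
Conditions: 4 (10 equiv), BF3·OEt2 (2 equiv), CH2Cl2, −20 °C to rt
Reagents that add atoms: none
Why: Friedel–Crafts alkylation by the O1-stabilised C4 benzylic cation released from the 4-acetate, para to a benzyloxy group of the electron-rich diether in excess, with 3-acetoxy participation (acyloxonium, as in 1,2-trans C-aryl glycosylation) and the equatorial preference both sending the arene to the face trans to O3, which sets C4 of the lower unit as 3,4-trans (2,4-cis).

Step 3
Reactants: 5
Product: 6 (2R,3S,4S)-4-[4,5-bis(benzyloxy)-2-bromophenyl]-2-(3,4-diacetoxyphenyl)chromane-3,7-diyl diacetate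
Conditions: NBS (1.0 equiv), MeCN, 0 °C, dark
Reagents that add atoms: N-bromosuccinimide, O=C1CCC(=O)N1Br
Why: Electrophilic aromatic bromination should select the only dialkoxy-activated ring at the site para to a benzyloxy group and ortho to the chromanyl carbon, which is why it is run while rings D and E are still deactivated as acetates.

Step 4
Reactants: 6
Product: 8 (2R,3S,4S)-3,7-bis(benzyloxy)-4-[4,5-bis(benzyloxy)-2-bromophenyl]-2-[3,4-bis(benzyloxy)phenyl]chromane, via tetraol 7 (not isolated)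
Conditions: K2CO3 (cat.), MeOH/THF, rt, Ar; evaporate; then NaH, BnBr, Bu4NI (cat.), DMF, 0 °C to rt
Reagents that add atoms: benzyl bromide, BrCc1ccccc1
Why: Zemplén-type transesterification removes the four acetates once their deactivating role is over, and Williamson benzylation of the crude tetraol gives base-stable ethers compatible with the organolithium step, without touching a stereocentre.

Step 5
Reactants: 9 4-bromo-3-chlorophenol
Product: 10 4-(benzyloxy)-1-bromo-2-chlorobenzene
Conditions: BnBr, K2CO3, DMF, rt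
Reagents that add atoms: benzyl bromide, BrCc1ccccc1
Why: Williamson ether synthesis on the phenoxide is straightforward and installs the same hydrogenolysable protecting group used elsewhere.

Step 6
Reactants: 10; 11 methyl (2S)-oxirane-2-carboxylate (methyl (S)-glycidate)
Product: 13 methyl (2S)-3-[4-(benzyloxy)-2-chlorophenyl]-2-hydroxypropanoate, via arylmagnesium bromide 12 (not isolated)
Conditions: Mg, THF, 40 °C; then added to 11, CuI (10 mol%), THF, −40 to −20 °C; aq. NH4Cl
Reagents that add atoms: none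
Why: Magnesium inserts into C–Br and not C–Cl, and the copper-catalysed Grignard opening of the glycidic ester at the unsubstituted epoxide carbon should outpace ester addition at low temperature, so the (S) centre of 11 is carried over unchanged to become C3 of the upper unit.

Step 7
Reactants: 13
Product: 14 methyl (2S)-2-(benzyloxy)-3-[4-(benzyloxy)-2-chlorophenyl]propanoate
Conditions: BnOC(=NH)CCl3, TfOH (5 mol%), CH2Cl2/cyclohexane, 0 °C to rt
Reagents that add atoms: benzyl 2,2,2-trichloroacetimidate, N=C(OCc1ccccc1)C(Cl)(Cl)Cl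
Why: Acid-catalysed O-benzylation with the trichloroacetimidate alkylates the α-hydroxy ester without base and hence without racemisation, and a benzyl ether cannot migrate to the neighbouring oxygen later as a silyl group could.

Step 8
Reactants: 14
Product: 15 (2S)-2-(benzyloxy)-3-[4-(benzyloxy)-2-chlorophenyl]-N-methoxy-N-methylpropanamide
Conditions: MeNH(OMe)·HCl, iPrMgCl, THF, −20 to 0 °C
Reagents that add atoms: N,O-dimethylhydroxylamine hydrochloride, CNOC.Cl
Why: The chloromagnesium amide of N,O-dimethylhydroxylamine converts the methyl ester directly into the Weinreb amide at low temperature, leaving the aryl chloride and the α-centre untouched.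

Step 9
Reactants: 8; 15
Product: 17 (2S)-2-(benzyloxy)-3-[4-(benzyloxy)-2-chlorophenyl]-1-{4,5-bis(benzyloxy)-2-[(2R,3S,4R)-3,7-bis(benzyloxy)-2-[3,4-bis(benzyloxy)phenyl]chroman-4-yl]phenyl}propan-1-one, via aryllithium 16 (not isolated)
Conditions: tBuLi (2.1 equiv), THF, −78 °C; then 15, −78 to −40 °C; aq. NH4Cl
Reagents that add atoms: none
Why: Bromine–lithium exchange gives the aryllithium, which is acylated by the Weinreb amide through a stable chelated tetrahedral adduct that collapses to the ketone only on work-up, the aryl chloride of 15 (chosen over a bromide for this reason) being inert to halogen–metal exchange.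

Step 10
Reactants: 17
Product: 18 (1R,2S)-2-(benzyloxy)-3-[4-(benzyloxy)-2-chlorophenyl]-1-{4,5-bis(benzyloxy)-2-[(2R,3S,4R)-3,7-bis(benzyloxy)-2-[3,4-bis(benzyloxy)phenyl]chroman-4-yl]phenyl}propan-1-ol
Conditions: Zn(BH4)2, Et2O/CH2Cl2, −30 to 0 °C; aq. NH4Cl
Reagents that add atoms: none
Why: Cram-chelate (chelation-controlled) reduction, in which zinc ties the ketone oxygen to the α-benzyloxy oxygen and hydride enters from the face of the α-hydrogen, should give the anti (erythro) alcohol and so set C2 of the upper unit as R relative to the (S) centre from 11.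

Step 11
Reactants: 18
Product: 19 (2R,3S)-3,7-bis(benzyloxy)-2-{4,5-bis(benzyloxy)-2-[(2R,3S,4R)-3,7-bis(benzyloxy)-2-[3,4-bis(benzyloxy)phenyl]chroman-4-yl]phenyl}chromane (octa-O-benzyl ether of the target)
Conditions: Pd(OAc)2 (5 mol%), 2-(di-tert-butylphosphino)-1,1'-binaphthyl (6 mol%), Cs2CO3, toluene, 80 °C
Reagents that add atoms: none
Why: Intramolecular Buchwald–Hartwig etherification: zerovalent palladium formed in situ inserts into the C8a–Cl bond of ring A, the C2 hydroxyl is deprotonated on palladium by Cs2CO3, and C–O reductive elimination from the seven-membered oxapalladacycle forges O1–C8a. The closest known reaction type is the palladium/di-tert-butylbiarylphosphine cyclisation of secondary 3-(2-haloaryl)propanols to chromans, which proceeds without loss of configuration at the carbinol. Ring C closes as a six-membered ring by attack of O1 on the ipso carbon C8a (formally 6-exo with respect to the breaking C–Cl bond). No stereocentre is created: the C2–O and C3–O bonds are never broken, so the (2R,3S) 2,3-trans relationship fixed in steps 6 and 10 is carried through, and the weak carbonate base offers no pathway for epimerisation. The step needs C–O reductive elimination to outrun β-hydride elimination of the benzylic palladium alkoxide, which the bulky electron-rich ligand should secure, and it needs ring-size control, which the substrate secures because O3 is benzyl-capped (no five-membered closure) and C8a carries the only carbon–halogen bond.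

Step 12
Reactants: 19
Product: 20 (2R,3S)-2-{2-[(2R,3S,4R)-2-(3,4-dihydroxyphenyl)-3,7-dihydroxychroman-4-yl]-4,5-dihydroxyphenyl}chromane-3,7-diol (CNP0244903.3)
Conditions: H2 (1 atm), Pd(OH)2/C, THF/MeOH, rt
Reagents that add atoms: none
Why: Catalytic hydrogenolysis should cleave all eight O-benzyl ethers, while the cyclic benzylic O1–C2 bonds of both flavan units and the diarylmethine C4 are expected to survive these mild conditions, as in catechin and proanthocyanidin chemistry.

Compound list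
1 | (2R,3R)-fustin, (2R,3R)-2-(3,4-dihydroxyphenyl)-3,7-dihydroxychroman-4-one | O=C1c2ccc(O)cc2O[C@H](c2ccc(O)c(O)c2)[C@H]1O | starting material
2 | (+)-mollisacacidin, (2R,3S,4R)-2-(3,4-dihydroxyphenyl)chromane-3,4,7-triol | O[C@@H]1c2ccc(O)cc2O[C@H](c2ccc(O)c(O)c2)[C@H]1O | intermediate
3 | (2R,3R,4R)-2-(3,4-diacetoxyphenyl)chromane-3,4,7-triyl triacetate | CC(=O)O[C@@H]1c2ccc(OC(C)=O)cc2O[C@H](c2ccc(OC(C)=O)c(OC(C)=O)c2)[C@H]1OC(C)=O | intermediate
4 | 1,2-bis(benzyloxy)benzene | C(Oc1ccccc1OCc1ccccc1)c1ccccc1 | starting material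
5 | (2R,3S,4R)-4-[3,4-bis(benzyloxy)phenyl]-2-(3,4-diacetoxyphenyl)chromane-3,7-diyl diacetate | C(c1ccccc1)Oc1ccc(cc1OCc1ccccc1)[C@@H]1c2ccc(OC(C)=O)cc2O[C@H](c2ccc(OC(C)=O)c(OC(C)=O)c2)[C@H]1OC(C)=O | intermediate
6 | (2R,3S,4S)-4-[4,5-bis(benzyloxy)-2-bromophenyl]-2-(3,4-diacetoxyphenyl)chromane-3,7-diyl diacetate | C(c1ccccc1)Oc1cc(Br)c(cc1OCc1ccccc1)[C@@H]1c2ccc(OC(C)=O)cc2O[C@H](c2ccc(OC(C)=O)c(OC(C)=O)c2)[C@H]1OC(C)=O | intermediate
7 | (2R,3S,4S)-4-[4,5-bis(benzyloxy)-2-bromophenyl]-2-(3,4-dihydroxyphenyl)chromane-3,7-diol | C(c1ccccc1)Oc1cc(Br)c(cc1OCc1ccccc1)[C@@H]1c2ccc(O)cc2O[C@H](c2ccc(O)c(O)c2)[C@H]1O | intermediate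
8 | (2R,3S,4S)-3,7-bis(benzyloxy)-4-[4,5-bis(benzyloxy)-2-bromophenyl]-2-[3,4-bis(benzyloxy)phenyl]chromane | C(c1ccccc1)Oc1cc(Br)c(cc1OCc1ccccc1)[C@@H]1c2ccc(OCc3ccccc3)cc2O[C@H](c2ccc(OCc3ccccc3)c(OCc3ccccc3)c2)[C@H]1OCc1ccccc1 | intermediate
9 | 4-bromo-3-chlorophenol | Oc1ccc(Br)c(Cl)c1 | starting material
10 | 4-(benzyloxy)-1-bromo-2-chlorobenzene | Clc1cc(OCc2ccccc2)ccc1Br | intermediate
11 | methyl (2S)-oxirane-2-carboxylate | COC(=O)[C@@H]1CO1 | starting material
12 | [4-(benzyloxy)-2-chlorophenyl]magnesium bromide | Clc1cc(OCc2ccccc2)ccc1[Mg]Br | intermediate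
13 | methyl (2S)-3-[4-(benzyloxy)-2-chlorophenyl]-2-hydroxypropanoate | COC(=O)[C@@H](O)Cc1ccc(OCc2ccccc2)cc1Cl | intermediate
14 | methyl (2S)-2-(benzyloxy)-3-[4-(benzyloxy)-2-chlorophenyl]propanoate | COC(=O)[C@@H](OCc1ccccc1)Cc1ccc(OCc2ccccc2)cc1Cl | intermediate
15 | (2S)-2-(benzyloxy)-3-[4-(benzyloxy)-2-chlorophenyl]-N-methoxy-N-methylpropanamide | CON(C)C(=O)[C@@H](OCc1ccccc1)Cc1ccc(OCc2ccccc2)cc1Cl | intermediate
16 | {4,5-bis(benzyloxy)-2-[(2R,3S,4R)-3,7-bis(benzyloxy)-2-[3,4-bis(benzyloxy)phenyl]chroman-4-yl]phenyl}lithium | [Li]c1cc(OCc2ccccc2)c(OCc2ccccc2)cc1[C@@H]1c2ccc(OCc3ccccc3)cc2O[C@H](c2ccc(OCc3ccccc3)c(OCc3ccccc3)c2)[C@H]1OCc1ccccc1 | intermediate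
17 | (2S)-2-(benzyloxy)-3-[4-(benzyloxy)-2-chlorophenyl]-1-{4,5-bis(benzyloxy)-2-[(2R,3S,4R)-3,7-bis(benzyloxy)-2-[3,4-bis(benzyloxy)phenyl]chroman-4-yl]phenyl}propan-1-one | O=C([C@@H](OCc1ccccc1)Cc1ccc(OCc2ccccc2)cc1Cl)c1cc(OCc2ccccc2)c(OCc2ccccc2)cc1[C@@H]1c2ccc(OCc3ccccc3)cc2O[C@H](c2ccc(OCc3ccccc3)c(OCc3ccccc3)c2)[C@H]1OCc1ccccc1 | intermediate
18 | (1R,2S)-2-(benzyloxy)-3-[4-(benzyloxy)-2-chlorophenyl]-1-{4,5-bis(benzyloxy)-2-[(2R,3S,4R)-3,7-bis(benzyloxy)-2-[3,4-bis(benzyloxy)phenyl]chroman-4-yl]phenyl}propan-1-ol | O[C@H](c1cc(OCc2ccccc2)c(OCc2ccccc2)cc1[C@@H]1c2ccc(OCc3ccccc3)cc2O[C@H](c2ccc(OCc3ccccc3)c(OCc3ccccc3)c2)[C@H]1OCc1ccccc1)[C@@H](OCc1ccccc1)Cc1ccc(OCc2ccccc2)cc1Cl | intermediate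
19 | (2R,3S)-3,7-bis(benzyloxy)-2-{4,5-bis(benzyloxy)-2-[(2R,3S,4R)-3,7-bis(benzyloxy)-2-[3,4-bis(benzyloxy)phenyl]chroman-4-yl]phenyl}chromane | C(c1ccccc1)Oc1ccc2c(c1)O[C@H](c1cc(OCc3ccccc3)c(OCc3ccccc3)cc1[C@@H]1c3ccc(OCc4ccccc4)cc3O[C@H](c3ccc(OCc4ccccc4)c(OCc4ccccc4)c3)[C@H]1OCc1ccccc1)[C@@H](OCc1ccccc1)C2 | intermediate
20 | (2R,3S)-2-{2-[(2R,3S,4R)-2-(3,4-dihydroxyphenyl)-3,7-dihydroxychroman-4-yl]-4,5-dihydroxyphenyl}chromane-3,7-diol (CNP0244903.3) | Oc1ccc2c(c1)O[C@H](c1cc(O)c(O)cc1[C@@H]1c3ccc(O)cc3O[C@H](c3ccc(O)c(O)c3)[C@H]1O)[C@@H](O)C2 | target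

Total step count: 12. Longest linear sequence: 8 steps (steps 1–4 then 9–12 from fustin; equally steps 5–12 from 4-bromo-3-chlorophenol).

Steps most likely to fail

Step 2. The C4 cation may be captured at C6 of ring D of a second molecule of 3 or of product 5 about as fast as by the only moderately nucleophilic diether 4, leading to self-alkylation and oligomers. The fallback sets out from 3 and replaces 4 by the far more nucleophilic free phenol 2-(benzyloxy)phenol (BF3·OEt2, CH2Cl2). C-alkylation para to the free hydroxyl (any O-alkylated material re-ionising under the Lewis acid) should give (2R,3S,4R)-4-[3-(benzyloxy)-4-hydroxyphenyl]-2-(3,4-diacetoxyphenyl)chromane-3,7-diyl diacetate F1. The phenol is then capped under neutral Mitsunobu conditions (BnOH, PPh3, DIAD, THF) that leave the acetates alone, and the route is rejoined at 5.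

Step 11. β-Hydride elimination of the hindered benzylic palladium alkoxide (oxidation at C2 with hydrodechlorination) may outrun C–O reductive elimination. The fallback sets out from 18 and separates the two events. Miyaura borylation of the aryl chloride with a weak base that does not form the alkoxide (Pd(OAc)2, 2-dicyclohexylphosphino-2',4',6'-triisopropylbiphenyl, B2pin2, KOAc, dioxane, 100 °C) should give (1R,2S)-2-(benzyloxy)-3-[4-(benzyloxy)-2-(4,4,5,5-tetramethyl-1,3,2-dioxaborolan-2-yl)phenyl]-1-{4,5-bis(benzyloxy)-2-[(2R,3S,4R)-3,7-bis(benzyloxy)-2-[3,4-bis(benzyloxy)phenyl]chroman-4-yl]phenyl}propan-1-ol F2. A copper-mediated oxidative Chan–Lam etherification (Cu(OAc)2, pyridine, 4 Å molecular sieves, air, CH2Cl2) then closes the same O1–C8a bond and rejoins the route at 19.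

Step 9. The aryllithium 16, flanked by the bulky chromanyl group, may act as a base (α-deprotonation of the amide, then quench) instead of adding to the amide carbonyl. The fallback sets out from 15 and 8 and uses a smaller, more reactive electrophile. DIBAL-H reduction of 15 at −78 °C gives (2S)-2-(benzyloxy)-3-[4-(benzyloxy)-2-chlorophenyl]propanal F3. Addition of 16 (from 8 as before) to this aldehyde gives (2S)-2-(benzyloxy)-3-[4-(benzyloxy)-2-chlorophenyl]-1-{4,5-bis(benzyloxy)-2-[(2R,3S,4R)-3,7-bis(benzyloxy)-2-[3,4-bis(benzyloxy)phenyl]chroman-4-yl]phenyl}propan-1-ol as a mixture of C1 epimers F4. Dess–Martin oxidation of the mixture rejoins the route at ketone 17, so that step 10 still sets C2.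

Further compounds
F1 | step 2 | (2R,3S,4R)-4-[3-(benzyloxy)-4-hydroxyphenyl]-2-(3,4-diacetoxyphenyl)chromane-3,7-diyl diacetate | Oc1ccc(cc1OCc1ccccc1)[C@@H]1c2ccc(OC(C)=O)cc2O[C@H](c2ccc(OC(C)=O)c(OC(C)=O)c2)[C@H]1OC(C)=O
F2 | step 11 | (1R,2S)-2-(benzyloxy)-3-[4-(benzyloxy)-2-(4,4,5,5-tetramethyl-1,3,2-dioxaborolan-2-yl)phenyl]-1-{4,5-bis(benzyloxy)-2-[(2R,3S,4R)-3,7-bis(benzyloxy)-2-[3,4-bis(benzyloxy)phenyl]chroman-4-yl]phenyl}propan-1-ol | O[C@H](c1cc(OCc2ccccc2)c(OCc2ccccc2)cc1[C@@H]1c2ccc(OCc3ccccc3)cc2O[C@H](c2ccc(OCc3ccccc3)c(OCc3ccccc3)c2)[C@H]1OCc1ccccc1)[C@@H](OCc1ccccc1)Cc1ccc(OCc2ccccc2)cc1B1OC(C)(C)C(C)(C)O1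
F3 | step 9 | (2S)-2-(benzyloxy)-3-[4-(benzyloxy)-2-chlorophenyl]propanal | O=C[C@@H](OCc1ccccc1)Cc1ccc(OCc2ccccc2)cc1Cl
F4 | step 9 | (2S)-2-(benzyloxy)-3-[4-(benzyloxy)-2-chlorophenyl]-1-{4,5-bis(benzyloxy)-2-[(2R,3S,4R)-3,7-bis(benzyloxy)-2-[3,4-bis(benzyloxy)phenyl]chroman-4-yl]phenyl}propan-1-ol, mixture of C1 epimers | OC(c1cc(OCc2ccccc2)c(OCc2ccccc2)cc1[C@@H]1c2ccc(OCc3ccccc3)cc2O[C@H](c2ccc(OCc3ccccc3)c(OCc3ccccc3)c2)[C@H]1OCc1ccccc1)[C@@H](OCc1ccccc1)Cc1ccc(OCc2ccccc2)cc1Cl
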